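**Plan**

1. Retrosynthesis cuts the C8 urocanate ester and the C4 ketal/hemiketal exchange, then the ring bond C1–C2 of the ten-membered carbocycle, then C3–C4 (vinyl addition to a butenolide), C7–C8 (vinylogous aldol) and finally the two cyclobutanone bonds that tie C1 and C10 to a ketene.
2. The feature that allows the C1–C2 cut: C1 is a carbon of ring A (the cyclohexene) that can carry a carboxyl group, and C2–C3 are the CH2 and the ester-bearing CH next to the ketal carbon C4 of the oxygen-bridged dihydrofuran (O joins C4 and C7), so they can be stored as an acrylate on C4.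
3. Forward order: ring A with its C1 carbon and C8 aldehyde from (R)-α-phellandrene, then the C4–C7 butenolide, then the dihydrofuran methyl ketal carrying the acrylate, and last the ten-membered ring by radical C1–C2 closure.
4. Stereochemistry: C14 comes from phellandrene; C1 and C10 from the ketene cycloaddition anti to the isopropyl group; C7 and C8 from a catalyst-controlled vinylogous aldol; C4 is chosen at ketalisation and is locked by the bridge.
5. C1 is re-formed in the ring closure under control of the C10 tether and the C14 isopropyl group; C3 is settled by equilibration in the last step.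

Key step: step 17

Atom numbers are those of the target: C1 and C10 are the ring-fusion carbons, C2H2, C3 (ester CH), C4 (hemiketal), C5=C6, C7 (methyl, ether O), C8 (acyloxy CH), C9H2, C11(Me)=C12, C13H2, C14 (isopropyl CH).

Assumption 1: the natural configuration at C3, an epimerisable position of a hemiketal that can open to a β-keto ester, is the thermodynamically preferred one.

Assumption 2: the Ti(OiPr)4/BINOL catalyst shows the same sense of induction with the 5-methyl siloxyfuran as with the parent; if the sense is opposite, the (S)-ligand is used in step 9.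

Assumption 3: (E)-N-methylurocanic acid is bought.

**Route**

Step 1
Reactants: 1 (R)-α-phellandrene; 2 trichloroacetyl chloride
Product: 3 cis-fused dichlorocyclobutanone (C=O carbon on C1, CCl2 on C10, both anti to the C14 isopropyl group; 1R,10R,14R)
Conditions: Zn dust, Et2O, ultrasound, 20 °C
Reagents that add atoms: none
Why: Ketene–alkene [2+2] cycloaddition of dichloroketene made in the flask, which takes the disubstituted diene alkene with its carbonyl carbon at the diene terminus (C1) and approaches anti to the isopropyl group, setting C1 and C10 cis to each other.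

Step 2
Reactants: 3 cis-fused dichlorocyclobutanone
Product: 4 cis-fused cyclobutanone (1R,10R,14R)
Conditions: Zn dust, AcOH, 25 to 60 °C
Reagents that add atoms: none
Why: Reductive dechlorination of an α,α-dichloroketone with zinc, which leaves the ring alkene and the ring fusion untouched.

Step 3
Reactants: 4 cis-fused cyclobutanone
Product: 5 (E)-α-(dimethylaminomethylene)cyclobutanone
Conditions: t-BuOCH(NMe2)2, neat, 60 °C
Reagents that add atoms: Bredereck's reagent, CN(C)C(OC(C)(C)C)N(C)C
Why: Aminomethylenation of the only CH2 next to the ketone with Bredereck's reagent, which brings in the carbon that becomes C8.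

Step 4
Reactants: 5 (E)-α-(dimethylaminomethylene)cyclobutanone
Product: 6 methyl C1-carboxylate with a C10 CH2CH(OMe)2 side chain (1R,10R,14R)
Conditions: p-TsOH·H2O (1.2 equiv), MeOH, reflux
Reagents that add atoms: methanol, CO
Why: Acid-mediated methanolysis and retro-Claisen opening of the strained β-amino enone, which splits the four-membered ring between the carbonyl carbon (now the C1 ester) and the former CH2 (now C9, carrying C8 as a dimethyl acetal).

Step 5
Reactants: 6 ester acetal
Product: 7 C1 hydroxymethyl acetal
Conditions: LiAlH4, THF, 0 °C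
Reagents that add atoms: none
Why: Hydride reduction of the ester to the primary alcohol, which hides the C1 carbon from the organolithium of step 11 and from the second methyl ester made later.

Step 6
Reactants: 7 C1 hydroxymethyl acetal
Product: 8 C1 CH2OTBS acetal
Conditions: TBSCl, imidazole, CH2Cl2, 0 to 20 °C
Reagents that add atoms: tert-butyldimethylsilyl chloride, CC(C)(C)[Si](C)(C)Cl
Why: Silyl protection of the primary alcohol, needed because the free alcohol would close onto the C8 aldehyde as a lactol.

Step 7
Reactants: 8 C1 CH2OTBS acetal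
Product: 9 C8 aldehyde (1R,10R,14R)
Conditions: PPTS (cat.), acetone/H2O, 40 °C
Reagents that add atoms: water, O
Why: Mild acid hydrolysis of a dimethyl acetal of an unhindered aldehyde, under alcohol-free conditions in which a primary TBS ether survives.

Step 8
Reactants: 10 α-angelica lactone
Product: 11 5-methyl-2-(trimethylsilyloxy)furan
Conditions: TMSOTf, Et3N, Et2O, 0 °C
Reagents that add atoms: trimethylsilyl triflate, C[Si](C)(C)OS(=O)(=O)C(F)(F)F
Why: Soft enolisation and O-silylation of the butenolide to the aromatic siloxyfuran, the standard donor for vinylogous Mukaiyama aldol reactions.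

Step 9
Reactants: 9 C8 aldehyde; 11 5-methyl-2-(trimethylsilyloxy)furan
Product: 13 butenolide alcohol (7S,8S; C7 quaternary with methyl and lactone oxygen, C8 carbinol), via trimethylsilyl ether 12 (not isolated)
Conditions: Ti(OiPr)4/(R)-BINOL (20 mol %), Et2O, −20 °C; then aq. citric acid, THF
Reagents that add atoms: none
Why: Chiral Lewis acid-catalysed vinylogous Mukaiyama aldol reaction in which the siloxyfuran attacks through its methyl-bearing γ-carbon, the Ti–BINOL complex selects the aldehyde face (C8) over the weak bias of the remote C10 centre, and the open transition state usual for Lewis acid-promoted siloxyfuran additions gives the syn C7–O/C8–O relationship.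

Step 10
Reactants: 13 butenolide alcohol
Product: 14 butenolide C8 TBS ether
Conditions: TBSOTf, 2,6-lutidine, CH2Cl2, −40 to 0 °C
Reagents that add atoms: tert-butyldimethylsilyl triflate, CC(C)(C)[Si](C)(C)OS(=O)(=O)C(F)(F)F
Why: Silylation of a hindered secondary alcohol with the silyl triflate, giving an ether that outlasts the acid of step 12 because it sits next to the quaternary C7.

Step 11
Reactants: 14 butenolide C8 TBS ether; 15 2-bromoprop-2-en-1-ol
Product: 16 C4 hemiketal carrying the 3-hydroxyprop-1-en-2-yl group (C4 anomers in equilibrium)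
Conditions: 15, t-BuLi (3 equiv per 15), Et2O, −78 to 0 °C; then 14, THF, −78 °C; aq. NH4Cl at −78 °C
Reagents that add atoms: none
Why: 1,2-Addition of a vinyllithium (the O,C-dilithio derivative of 2-bromoallyl alcohol from bromine–lithium exchange) to the lactone carbonyl, which stops at the lithium hemiketal at −78 °C and forms the C3–C4 bond with C2 already attached as the methylene.

Step 12
Reactants: 16 C4 hemiketal
Product: 17 dihydrofuran methyl ketal diol (4R,7S,8S; C3 arm cis to the C8 arm, free C1 CH2OH and allylic CH2OH, C8 OTBS kept)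
Conditions: CSA (cat.), MeOH/CH2Cl2, 0 to 20 °C; Et3N
Reagents that add atoms: methanol, CO
Why: Acid-catalysed ketalisation through the doubly allylic oxocarbenium ion, with methanolysis of the primary TBS ether in the same pot; C4 forms as a separable pair of anomers, of which the one with the C3 arm cis to the C8 arm is taken on and the other is returned to the same conditions.

Step 13
Reactants: 17 dihydrofuran methyl ketal diol
Product: 18 α-substituted acrolein (C1 CH2OH untouched)
Conditions: MnO2, CH2Cl2, 20 °C
Reagents that add atoms: none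
Why: MnO2 oxidation, which is selective for the allylic alcohol over the saturated primary alcohol on C1.

Step 14
Reactants: 18 α-substituted acrolein
Product: 20 methyl acrylate on the C4 ketal (C1 CH2OH free), via acrylic acid 19 (not isolated)
Conditions: NaClO2, NaH2PO4, 2-methyl-2-butene, t-BuOH/H2O, 0 °C; then TMSCHN2, MeOH/toluene, 0 °C
Reagents that add atoms: sodium chlorite, [Na+].[O-]Cl=O; trimethylsilyldiazomethane, C[Si](C)(C)C=[N+]=[N-]
Why: Pinnick oxidation of the enal followed by diazoalkane esterification, which builds the C3 methyl ester without ever forming a C3 enolate next to the ketal.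

Step 15
Reactants: 20 methyl acrylate with free C1 CH2OH
Product: 22 C1 carboxylic acid, via C1 aldehyde 21 (not isolated)
Conditions: Dess–Martin periodinane, NaHCO3, CH2Cl2, 0 to 20 °C; then NaClO2, NaH2PO4, 2-methyl-2-butene, t-BuOH/H2O
Reagents that add atoms: sodium chlorite, [Na+].[O-]Cl=O
Why: Buffered Dess–Martin oxidation and Pinnick oxidation of the one remaining alcohol; epimerisation at C1 in the aldehyde is of no consequence because C1 becomes a radical in step 17.

Step 16
Reactants: 22 C1 carboxylic acid; 23 N-hydroxyphthalimide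
Product: 24 C1 N-acyloxyphthalimide carrying the dihydrofuran ketal acrylate (4R,7S,8S,10R,14R)
Conditions: DIC, DMAP (cat.), CH2Cl2, 20 °C
Reagents that add atoms: none
Why: Carbodiimide (Steglich-type) esterification, the usual way to make redox-active esters, including those of hindered secondary acids.

Step 17
Reactants: 24 C1 N-acyloxyphthalimide
Product: 25 bridged bicyclic methyl ketal with C8 TBS ether (1R,3R,4R,7S,8S,10R,14R; a C3 epimer may accompany it and is carried along)
Conditions: controlled-potential electrolysis (−1.3 V vs Ag/AgCl), RVC cathode, Zn anode, undivided cell, Bu4NPF6, DMF, CF3CH2OH (10 equiv), 2 mM, 20 °C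
Reagents that add atoms: none
Why: One-electron reduction of the N-acyloxyphthalimide at the carbon cathode fragments it into phthalimide anion, CO2 and the secondary C1 radical, which adds to the unsubstituted acrylate terminus C2; the ester-stabilised C3 radical is then reduced and protonated by trifluoroethanol before the enolate can expel an alkoxy group from C4. The closest known reaction type is the reductive decarboxylative Giese addition of redox-active esters, combined with radical macrocyclisation onto acrylates. The ten-membered ring closes in a 10-endo-trig mode, with C2 and C3 both inside the new ring. C1 is set by the substrate: the acceptor is delivered from the C10 side chain and bonds anti to the neighbouring C14 isopropyl group, giving the cis ring fusion, whereas C3 is set by an uncontrolled protonation and is settled in step 20. The step needs attack at C2 in preference to 6-exo attack at C6 of the dihydrofuran and to reduction of the C1 radical. It relies on polarity matching of the nucleophilic alkyl radical with the electron-poor acrylate, on the cis placement of both arms on the dihydrofuran, on high dilution and on a potential too positive to reduce alkyl radicals.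

Step 18
Reactants: 25 bridged bicyclic methyl ketal with C8 TBS ether
Product: 26 C8 alcohol (methyl ketal kept)
Conditions: TBAF, AcOH, THF, 20 to 45 °C
Reagents that add atoms: none
Why: Fluoride cleavage of the silyl ether, buffered with acetic acid so that the C3 proton next to the ketal is not removed.

Step 19
Reactants: 26 C8 alcohol; 27 (E)-N-methylurocanic acid
Product: 28 C8 N-methylurocanate of the methyl ketal
Conditions: DCC, DMAP, CH2Cl2, 20 °C
Reagents that add atoms: none
Why: Steglich esterification of the only free hydroxyl; the ketal keeps C4–OH masked, as in urocanoylations of related C4 ketals.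

Step 20
Reactants: 28 C8 N-methylurocanate of the methyl ketal
Product: 29 target CNP0113846.1 (1R,3R,4R,7S,8S,10R,14R)
Conditions: CSA (2 equiv), CH2Cl2/H2O, 20 °C; aq. NaHCO3
Reagents that add atoms: water, O
Why: Acid hydrolysis of the allylic methyl ketal to the hemiketal (one equivalent of acid is held by the imidazole); the hemiketal opens reversibly to the C4 ketone, through which C3 equilibrates to the more stable epimer, while C4 stays fixed by the bridge.

**Compound list**

1 | (R)-α-phellandrene | CC1=CC[C@H](C(C)C)C=C1 | starting material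
2 | trichloroacetyl chloride | ClC(Cl)(Cl)C(Cl)=O | starting material
3 | cis-fused dichlorocyclobutanone | O=C1[C@@H]2[C@@H](C(C)C)CC=C(C)[C@@H]2C1(Cl)Cl | intermediate
4 | cis-fused cyclobutanone | O=C1[C@@H]2[C@@H](C(C)C)CC=C(C)[C@@H]2C1 | intermediate
5 | (E)-α-(dimethylaminomethylene)cyclobutanone | O=C1[C@@H]2[C@@H](C(C)C)CC=C(C)[C@@H]2/C1=C\N(C)C | intermediate
6 | methyl C1-carboxylate with C10 CH2CH(OMe)2 chain | COC(=O)[C@@H]1[C@@H](C(C)C)CC=C(C)[C@@H]1CC(OC)OC | intermediate
7 | C1 hydroxymethyl acetal | OC[C@@H]1[C@@H](C(C)C)CC=C(C)[C@@H]1CC(OC)OC | intermediate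
8 | C1 CH2OTBS acetal | CC(C)(C)[Si](C)(C)OC[C@@H]1[C@@H](C(C)C)CC=C(C)[C@@H]1CC(OC)OC | intermediate
9 | C8 aldehyde | CC(C)(C)[Si](C)(C)OC[C@@H]1[C@@H](C(C)C)CC=C(C)[C@@H]1CC=O | intermediate
10 | α-angelica lactone | CC1=CCC(=O)O1 | starting material
11 | 5-methyl-2-(trimethylsilyloxy)furan | Cc1ccc(O[Si](C)(C)C)o1 | intermediate
12 | trimethylsilyl ether of the aldol adduct | CC(C)(C)[Si](C)(C)OC[C@@H]1[C@@H](C(C)C)CC=C(C)[C@@H]1C[C@H](O[Si](C)(C)C)[C@]2(C)C=CC(=O)O2 | intermediate (not isolated)
13 | butenolide alcohol (7S,8S) | CC(C)(C)[Si](C)(C)OC[C@@H]1[C@@H](C(C)C)CC=C(C)[C@@H]1C[C@H](O)[C@]2(C)C=CC(=O)O2 | intermediate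
14 | butenolide C8 TBS ether | CC(C)(C)[Si](C)(C)OC[C@@H]1[C@@H](C(C)C)CC=C(C)[C@@H]1C[C@H](O[Si](C)(C)C(C)(C)C)[C@]2(C)C=CC(=O)O2 | intermediate
15 | 2-bromoprop-2-en-1-ol | OCC(Br)=C | starting material
16 | C4 hemiketal with 3-hydroxyprop-1-en-2-yl group (C4 anomers) | CC(C)(C)[Si](C)(C)OC[C@@H]1[C@@H](C(C)C)CC=C(C)[C@@H]1C[C@H](O[Si](C)(C)C(C)(C)C)[C@]2(C)C=CC(O)(C(=C)CO)O2 | intermediate
17 | dihydrofuran methyl ketal diol (4R) | OC[C@@H]1[C@@H](C(C)C)CC=C(C)[C@@H]1C[C@H](O[Si](C)(C)C(C)(C)C)[C@]2(C)C=C[C@](OC)(C(=C)CO)O2 | intermediate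
18 | α-substituted acrolein | OC[C@@H]1[C@@H](C(C)C)CC=C(C)[C@@H]1C[C@H](O[Si](C)(C)C(C)(C)C)[C@]2(C)C=C[C@](OC)(C(=C)C=O)O2 | intermediate
19 | acrylic acid | OC[C@@H]1[C@@H](C(C)C)CC=C(C)[C@@H]1C[C@H](O[Si](C)(C)C(C)(C)C)[C@]2(C)C=C[C@](OC)(C(=C)C(=O)O)O2 | intermediate (not isolated)
20 | methyl acrylate with free C1 CH2OH | OC[C@@H]1[C@@H](C(C)C)CC=C(C)[C@@H]1C[C@H](O[Si](C)(C)C(C)(C)C)[C@]2(C)C=C[C@](OC)(C(=C)C(=O)OC)O2 | intermediate
21 | C1 aldehyde | O=C[C@@H]1[C@@H](C(C)C)CC=C(C)[C@@H]1C[C@H](O[Si](C)(C)C(C)(C)C)[C@]2(C)C=C[C@](OC)(C(=C)C(=O)OC)O2 | intermediate (not isolated)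
22 | C1 carboxylic acid | OC(=O)[C@@H]1[C@@H](C(C)C)CC=C(C)[C@@H]1C[C@H](O[Si](C)(C)C(C)(C)C)[C@]2(C)C=C[C@](OC)(C(=C)C(=O)OC)O2 | intermediate
23 | N-hydroxyphthalimide | O=C1c2ccccc2C(=O)N1O | starting material
24 | C1 N-acyloxyphthalimide with dihydrofuran ketal acrylate | O=C(ON3C(=O)c4ccccc4C3=O)[C@@H]2[C@@H](C(C)C)CC=C(C)[C@@H]2C[C@H](O[Si](C)(C)C(C)(C)C)[C@]1(C)C=C[C@](OC)(C(=C)C(=O)OC)O1 | intermediate
25 | bridged bicyclic methyl ketal with C8 TBS ether | COC(=O)[C@@H]1C[C@@H]2[C@@H](C(C)C)CC=C(C)[C@@H]2C[C@H](O[Si](C)(C)C(C)(C)C)[C@]2(C)C=C[C@@]1(OC)O2 | intermediate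
26 | C8 alcohol of the bicyclic methyl ketal | COC(=O)[C@@H]1C[C@@H]2[C@@H](C(C)C)CC=C(C)[C@@H]2C[C@H](O)[C@]2(C)C=C[C@@]1(OC)O2 | intermediate
27 | (E)-N-methylurocanic acid | OC(=O)/C=C/c1cn(C)cn1 | starting material
28 | C8 N-methylurocanate of the methyl ketal | COC(=O)[C@@H]1C[C@@H]2[C@@H](C(C)C)CC=C(C)[C@@H]2C[C@H](OC(=O)/C=C/c2cn(C)cn2)[C@]2(C)C=C[C@@]1(OC)O2 | intermediate
29 | CNP0113846.1 | COC(=O)[C@@H]1C[C@@H]2[C@@H](C(C)C)CC=C(C)[C@@H]2C[C@H](OC(=O)/C=C/c2cn(C)cn2)[C@]2(C)C=C[C@@]1(O)O2 | target

**Step count and risks**

Total step count: 20. Longest linear sequence: 19 steps (steps 1 to 7 and 9 to 20, from (R)-α-phellandrene); step 8 is a one-step side branch.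

Steps most likely to fail:

Step 17. The C1 radical may be reduced or dimerise near the cathode before it reaches C2, may be captured in a 6-exo mode by the C5=C6 alkene, or may bond on the wrong face of C1 to give the trans ring fusion. The fallback sets out from acid 22 and replaces the electrode by a halide/silane chain process. Acid 22 is coupled with 1-hydroxypyridine-2(1H)-thione (DCC, dark) to the Barton thiohydroxamate ester F1. F1 is photolysed in the presence of excess iodoform to the C1 iodide F2 (decarboxylative iodination; iodine transfer at high iodoform concentration outruns ring closure, and the C1 epimer mixture is of no consequence). F2 is then added by syringe pump with (Me3Si)3SiH and AIBN to benzene at 80 °C at 2 mM, a classical iodide-based radical macrocyclisation in which the lifetime of the C1 radical is set by the silane concentration. The fallback comes back to the route at 25.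

Step 9. The catalyst may fail to override the remote C10 centre (poor facial selectivity at C8), or the methyl-bearing donor may erode the syn selectivity between C7 and C8. The fallback sets out from aldehyde 9 and builds both centres by a hydroxyl-directed epoxidation.
- Still–Gennari olefination with methyl 2-[bis(2,2,2-trifluoroethoxy)phosphoryl]propanoate (KHMDS, 18-crown-6) gives the (Z)-α-methyl enoate F3.
- DIBAL-H reduces it to the (Z)-allylic alcohol F4.
- Sharpless epoxidation (Ti(OiPr)4, D-(−)-diethyl tartrate, t-BuOOH, 4 Å sieves) gives the epoxy alcohol F5 and leaves the ring A alkene alone.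
- Dess–Martin oxidation gives the epoxy aldehyde F6.
- A second Still–Gennari olefination with methyl bis(2,2,2-trifluoroethyl)phosphonoacetate gives the (Z)-γ,δ-epoxy enoate F7.
- Catalytic CSA in CH2Cl2 makes the ester carbonyl open the epoxide at C7 with inversion and lactonise.

The net anti addition of the two oxygens across the (Z)-alkene gives the syn C7–O/C8–O pattern, and the fallback comes back to the route at 13.

Step 11. The tetrahedral intermediate may collapse and take up a second equivalent of the organolithium, or the hemiketal may open to the dienone and decompose. The fallback sets out from 14 and brings in C2–C3 at the ester oxidation level. The lithium enolate of methyl 3-(dimethylamino)propanoate (LDA, THF, −78 °C) adds to the lactone carbonyl in a Claisen-type reaction to give the hemiketal amino ester F8. CSA (2.2 equiv) in MeOH turns it into the methyl ketal amino ester F9, with the C1 silyl ether cleaved and the wanted C4 anomer separated. One equivalent of mCPBA at −20 °C gives the N-oxide F10, which on warming undergoes Cope elimination toward the only β-hydrogen (on C3). The fallback comes back to the route at 20, saving steps 13 and 14.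

**Further compounds**

F1 | step 17 | Barton thiohydroxamate ester of acid 22 | S=c1ccccn1OC(=O)[C@@H]2[C@@H](C(C)C)CC=C(C)[C@@H]2C[C@H](O[Si](C)(C)C(C)(C)C)[C@]3(C)C=C[C@](OC)(C(=C)C(=O)OC)O3
F2 | step 17 | C1 iodide (C1 epimers) | IC2[C@@H](C(C)C)CC=C(C)[C@@H]2C[C@H](O[Si](C)(C)C(C)(C)C)[C@]3(C)C=C[C@](OC)(C(=C)C(=O)OC)O3
F3 | step 9 | (Z)-α-methyl enoate | CC(C)(C)[Si](C)(C)OC[C@@H]1[C@@H](C(C)C)CC=C(C)[C@@H]1C/C=C(/C)C(=O)OC
F4 | step 9 | (Z)-allylic alcohol | CC(C)(C)[Si](C)(C)OC[C@@H]1[C@@H](C(C)C)CC=C(C)[C@@H]1C/C=C(/C)CO
F5 | step 9 | C7–C8 epoxy alcohol | CC(C)(C)[Si](C)(C)OC[C@@H]1[C@@H](C(C)C)CC=C(C)[C@@H]1C[C@@H]2O[C@]2(C)CO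
F6 | step 9 | C7–C8 epoxy aldehyde | CC(C)(C)[Si](C)(C)OC[C@@H]1[C@@H](C(C)C)CC=C(C)[C@@H]1C[C@@H]2O[C@]2(C)C=O
F7 | step 9 | (Z)-γ,δ-epoxy enoate | CC(C)(C)[Si](C)(C)OC[C@@H]1[C@@H](C(C)C)CC=C(C)[C@@H]1C[C@@H]2O[C@]2(C)/C=C\C(=O)OC
F8 | step 11 | hemiketal amino ester (C3 and C4 mixtures) | CC(C)(C)[Si](C)(C)OC[C@@H]1[C@@H](C(C)C)CC=C(C)[C@@H]1C[C@H](O[Si](C)(C)C(C)(C)C)[C@]2(C)C=CC(O)(C(CN(C)C)C(=O)OC)O2
F9 | step 11 | methyl ketal amino ester with free C1 CH2OH (C3 epimers) | OC[C@@H]1[C@@H](C(C)C)CC=C(C)[C@@H]1C[C@H](O[Si](C)(C)C(C)(C)C)[C@]2(C)C=C[C@](OC)(C(CN(C)C)C(=O)OC)O2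
F10 | step 11 | amine N-oxide of F9 | OC[C@@H]1[C@@H](C(C)C)CC=C(C)[C@@H]1C[C@H](O[Si](C)(C)C(C)(C)C)[C@]2(C)C=C[C@](OC)(C(C[N+](C)(C)[O-])C(=O)OC)O2
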